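The route rests on cutting the two ring B arms away from ring A: the C5–C6 and C9–C10 bonds. One operation makes both bonds and both stereocentres: a copper-catalysed asymmetric vinyl addition to C5 of 2,4,4-trimethylcyclohex-2-enone, with in-flask alkylation of the C10 enolate by 2,3-dibromopropene. It exploits the vicinal pair C5 (methine) and C10 (methyl-bearing quaternary carbon) shared by rings A and B. Their trans relationship (C10 methyl anti to H5) arises because the allyl group enters anti to the new vinyl group. The precursor is the achiral annulation enone from isobutyraldehyde and ethyl vinyl ketone. The product carries the C1 ketone, the C6=C7 vinyl group and a C9–C8 bromoalkene for ring B closure.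

Key step: step 2

Conventions and assumptions (remarks on the chemistry):
- Locants follow the target. Ring A is C1–C5 and C10 (gem-dimethyl on C4, methyl on C10). Ring B is C5–C10. Ring C is C8, C17, C15, C14, C13 (methyl), C12, C11, C9.
- α is the face of rings A/B that carries the C10 methyl; β is the face of H5. The target is 1β,3β-dibenzoyloxy, 2β,7β-diacetoxy, 8α-hydroxy, 9β-H, 11,17-dioxo, (1S,2R,3R,5R,7S,8S,9S,10R).
- (2S,3R)-8 maps onto 5R,10R of the target; the descriptor at C10 changes through CIP priorities only.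
- The terminal CH2 of the bromoallyl group is a sacrificial handle, excised in step 8. C17 is brought in later as a nucleophile, because only carbon attack on a C8 ketone from the β face gives the 8α hydroxyl.
- Assumption: the carbinol centres C11 (steps 13–28) and C17 (steps 20–28) are carried as epimer mixtures. Both become ketones in step 29.
- PMB = 4-methoxybenzyl, TBS = tert-butyldimethylsilyl, Bz = benzoyl. L* = a Josiphos-type ferrocenyl diphosphine, the enantiomer being chosen to give 5R.

Step 1
Reactants: 1 isobutyraldehyde; 2 ethyl vinyl ketone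
Product: 4 2,4,4-trimethylcyclohex-2-en-1-one, via keto aldehyde 3 (not isolated)
Conditions: H2SO4 (cat.), toluene, 45 °C then reflux (Dean–Stark)
Reagents that add atoms: none
Why: Acid-catalysed Michael addition of the aldehyde enol to the enone and intramolecular aldol condensation of keto aldehyde 3 (Robinson annulation) should give the enone, with water removed azeotropically and no stereocentre formed.

Step 2
Reactants: 4 2,4,4-trimethylcyclohex-2-en-1-one; 5 vinylmagnesium bromide; 6 2,3-dibromopropene
Product: 8 (2S,3R)-2-(2-bromoallyl)-2,4,4-trimethyl-3-vinylcyclohexan-1-one, via magnesium enolate 7 (not isolated)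
Conditions: CuBr·SMe2 (5 mol%), L* (6 mol%), tBuOMe/THF, −78 °C; then 6, DMPU, −78 → 0 °C
Reagents that add atoms: none
Why: Transmetalation of 5 to the ligated copper centre gives a chiral vinylcopper species that adds to C5 of 4 (the β-carbon, next to the gem-dimethyl carbon), and collapse of the adduct leaves bromomagnesium enolate 7, fully substituted at C10 and therefore regiochemically unambiguous. Addition of 6 with DMPU then C-alkylates C10 at the allylic bromide (direct and allylic displacement give the same 2-bromoallyl group), so C5–C6 and C9–C10 arise in one flask; the closest known reaction type is the copper-catalysed asymmetric conjugate addition of Grignard reagents to α-substituted cycloalkenones with in situ enolate alkylation. No ring is closed in this step. The C5 centre (R) is controlled by the chiral diphosphine on copper, and the C10 centre (S) by the substrate, because the electrophile approaches the enolate face opposite to the adjacent vinyl group. The step needs high enantiofacial selectivity and C- rather than O-alkylation without proton exchange; the ligand, the soft allylic electrophile, the polar co-solvent and the absence of a second enolisable position next to C10 are expected to secure these.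

Step 3
Reactants: 8 (2S,3R)-2-(2-bromoallyl)-2,4,4-trimethyl-3-vinylcyclohexan-1-one
Product: 9 (5R,6S)-6-(2-bromoallyl)-4,4,6-trimethyl-5-vinylcyclohex-2-en-1-one
Conditions: IBX, DMSO/toluene, 75 °C
Reagents that add atoms: none
Why: IBX-mediated α,β-dehydrogenation of the ketone can only run towards C2–C3 because C10 is quaternary, and it leaves both stereocentres and both isolated alkenes untouched.

Step 4
Reactants: 9 (5R,6S)-6-(2-bromoallyl)-4,4,6-trimethyl-5-vinylcyclohex-2-en-1-one
Product: 10 2β,3β-epoxy ketone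
Conditions: 30% aq. H2O2, NaOH (cat.), MeOH, 0 °C
Reagents that add atoms: hydrogen peroxide, OO
Why: In this Weitz–Scheffer nucleophilic epoxidation the hydroperoxide should add axially to C3 on the face of H5, away from the C10 methyl and the axial C4 methyl, and close on the same face, which sets C2 and C3 as the β-epoxide.

Step 5
Reactants: 10 2β,3β-epoxy ketone
Product: 11 allylic alcohol (3β-OH and C1=C2)
Conditions: N2H4·H2O, AcOH (cat.), MeOH, 0 °C → rt
Reagents that add atoms: none
Why: In the Wharton transposition the epoxy hydrazone fragments with loss of dinitrogen to the C1=C2 alkene, so the C3–O bond and its β configuration are carried over unchanged.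

Step 6
Reactants: 11 allylic alcohol (3β-OH and C1=C2)
Product: 12 PMB ether of 11
Conditions: NaH, PMBCl, Bu4NI (cat.), DMF, 0 °C → rt
Reagents that add atoms: 4-methoxybenzyl chloride, COc1ccc(CCl)cc1
Why: Williamson etherification of the hindered allylic alkoxide masks O3 with a group that survives bases, organometallics, fluoride and metathesis and is later removed oxidatively.

Step 7
Reactants: 12 PMB ether of 11
Product: 14 bicyclic 8-methylene PMB ether, via B-alkyl borane 13 (not isolated)
Conditions: 9-BBN, THF, rt; then Pd(dppf)Cl2 (5 mol%), 3 M aq. NaOH, THF, 60 °C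
Reagents that add atoms: none
Why: 9-BBN should hydroborate only the terminal vinyl group (bromoalkene and ring A alkene are far slower), and intramolecular B-alkyl Suzuki–Miyaura coupling of 13 with the alkenyl bromide closes ring B at C7–C8 as a methylenecyclohexane, the trans ring fusion being fixed already by C5 and C10.

Step 8
Reactants: 14 bicyclic 8-methylene PMB ether
Product: 16 8-ketone, via 8,17-diol 15 (not isolated)
Conditions: OsO4 (2 mol%), NaIO4, 2,6-lutidine, dioxane/H2O, rt
Reagents that add atoms: sodium periodate, [Na+].[O-]I(=O)(=O)=O (terminal oxidant; its oxygen reaches the product through catalytic osmium tetroxide, O=[Os](=O)(=O)=O)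
Why: In this Lemieux–Johnson cleavage the exposed 1,1-disubstituted alkene is osmylated and the diol is cleaved to the C8 ketone, while the ring A alkene is shielded by the C10 methyl on one face and the pseudoaxial PMB ether on the other.

Step 9
Reactants: 16 8-ketone
Product: 18 7β-hydroxy-8-ketone, via potassium enolate 17 (not isolated)
Conditions: KN(SiMe3)2, THF, −78 °C; then 2-(phenylsulfonyl)-3-phenyloxaziridine; AcOH quench
Reagents that add atoms: 2-(phenylsulfonyl)-3-phenyloxaziridine, O=S(=O)(c1ccccc1)N1OC1c1ccccc1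
Why: Kinetic deprotonation should occur at the open C7 methylene and not at the neopentyl C9, and enolate oxidation by the N-sulfonyloxaziridine anti to the C10 methyl gives the 7β alcohol, a centre that is erased in the next step.

Step 10
Reactants: 18 7β-hydroxy-8-ketone
Product: 19 diosphenol (7-hydroxy-Δ6-en-8-one)
Conditions: Dess–Martin periodinane, CH2Cl2, rt
Reagents that add atoms: none
Why: Dess–Martin oxidation of the α-hydroxy ketone gives the 7,8-dione, which should rest as the enol formed towards the accessible C6 and not towards the neopentyl C9.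

Step 11
Reactants: 19 diosphenol (7-hydroxy-Δ6-en-8-one)
Product: 20 7-(TBS-oxy)-Δ6-en-8-one
Conditions: TBSOTf, Et3N, CH2Cl2, −78 → 0 °C
Reagents that add atoms: tert-butyldimethylsilyl triflate, CC(C)(C)[Si](C)(C)OS(=O)(=O)C(F)(F)F
Why: O-silylation of the enol keeps C7 oxidised but sp2, so that C9 is the only enolisable position of ring B and no axial C7 substituent will later block the β face of C8.

Step 12
Reactants: 21 3-methylbut-3-en-1-ol
Product: 22 3-methylbut-3-enal
Conditions: Dess–Martin periodinane, CH2Cl2, 0 °C (used at once as a cold solution)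
Reagents that add atoms: none
Why: Dess–Martin oxidation gives the β,γ-unsaturated aldehyde without base, so the alkene should not move into conjugation before use.

Step 13
Reactants: 20 7-(TBS-oxy)-Δ6-en-8-one; 22 3-methylbut-3-enal
Product: 24 C9 aldol adduct (9-epi series), via lithium dienolate 23 (not isolated)
Conditions: LiN(iPr)2, THF, −78 °C; then 22; AcOH quench at −78 °C
Reagents that add atoms: none
Why: α′-Deprotonation gives the cross-conjugated dienolate, whose aldol addition forms C9–C11 next to a flat C1 (sp2 in ring A); the aldehyde should enter anti to the C10 methyl, which places C11 on the β face, and C11 itself forms as an inconsequential epimer mixture.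

Step 14
Reactants: 24 C9 aldol adduct (9-epi series)
Product: 25 TBS ether of 24
Conditions: TBSOTf, 2,6-lutidine, CH2Cl2, −78 °C
Reagents that add atoms: tert-butyldimethylsilyl triflate, CC(C)(C)[Si](C)(C)OS(=O)(=O)C(F)(F)F
Why: Silylation of the aldol hydroxyl prevents retro-aldol cleavage in the following base and organometallic steps.

Step 15
Reactants: 25 TBS ether of 24
Product: 27 C9-epimerised ketone (9β-H), via lithium enolate 26 (not isolated)
Conditions: LiN(iPr)2, THF, −78 → −40 °C; then AcOH, −78 °C
Reagents that add atoms: none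
Why: Deprotonation and kinetic reprotonation: the enolate is planar at C9 and should take up the proton on the β face, anti to the C10 methyl, which moves the C11 arm into the equatorial α position of the target.

Step 16
Reactants: 27 C9-epimerised ketone (9β-H); 5 vinylmagnesium bromide
Product: 28 tertiary alcohol (8α-OH and 8β-vinyl)
Conditions: CeCl3, THF, −78 → 0 °C; aqueous work-up
Reagents that add atoms: none
Why: Organocerium 1,2-addition (enolisation suppressed); with C7 sp2 and the C9 arm equatorial, only the axial C10 methyl differentiates the faces, so vinyl should enter from the β face and give the 8α alcohol with C17 equatorial.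

Step 17
Reactants: 28 tertiary alcohol (8α-OH and 8β-vinyl)
Product: 29 7-keto-8α-hydroxy compound
Conditions: HF·pyridine, pyridine, THF, 0 °C
Reagents that add atoms: none
Why: Buffered fluoride cleavage of the silyl enol ether, far faster than that of the secondary alkyl TBS ether, unmasks the C7 ketone.

Step 18
Reactants: 29 7-keto-8α-hydroxy compound
Product: 30 7β,8α-diol
Conditions: Me4NBH(OAc)3, MeCN/AcOH, −20 °C
Reagents that add atoms: none
Why: In this hydroxyl-directed (Saksena–Evans) reduction the 8α hydroxyl binds boron and hydride is delivered to C7 on the same α face, which sets the 7β alcohol trans-diaxial to O8.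

Step 19
Reactants: 30 7β,8α-diol
Product: 31 7β-acetate
Conditions: Ac2O, DMAP (cat.), pyridine, rt
Reagents that add atoms: acetic anhydride, CC(=O)OC(C)=O
Why: DMAP-catalysed acyl transfer acetylates the secondary C7 hydroxyl and leaves the tertiary C8 hydroxyl free, installing a final ester before any other secondary hydroxyl is present.

Step 20
Reactants: 31 7β-acetate
Product: 32 epoxide (8β-oxiranyl)
Conditions: VO(acac)2 (5 mol%), tBuOOH, CH2Cl2, 0 °C → rt
Reagents that add atoms: tert-butyl hydroperoxide, CC(C)(C)OO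
Why: Vanadium-catalysed hydroxyl-directed epoxidation should touch only the vinyl group allylic to the free tertiary alcohol; C17 forms as an epimer mixture of no consequence.

Step 21
Reactants: 32 epoxide (8β-oxiranyl); 5 vinylmagnesium bromide
Product: 33 homoallylic alcohol (C8 allyl carbinol arm)
Conditions: CuI (10 mol%), THF, −78 → −40 °C; cold aqueous quench
Reagents that add atoms: none
Why: Copper-catalysed SN2 opening at the terminal epoxide carbon forms C15–C14 and completes the C17–C15–C14 arm, the low temperature keeping the hindered C7 acetate from attack or migration.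

Step 22
Reactants: 33 homoallylic alcohol (C8 allyl carbinol arm)
Product: 34 bis-TBS diene
Conditions: TBSOTf, 2,6-lutidine, CH2Cl2, −78 °C
Reagents that add atoms: tert-butyldimethylsilyl triflate, CC(C)(C)[Si](C)(C)OS(=O)(=O)C(F)(F)F
Why: Silylation of the secondary C17 hydroxyl, much faster than that of the axial tertiary C8 hydroxyl, reserves O17 and O11 for the final oxidation.

Step 23
Reactants: 34 bis-TBS diene
Product: 35 tricyclic PMB ether
Conditions: RuCl2(=CHPh)(PCy3)(H2IMes) (second-generation Grubbs catalyst, 10 mol%), toluene (1 mM), 80 °C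
Reagents that add atoms: none
Why: Ring-closing metathesis of the allyl and methallyl arms, held gauche on adjacent equatorial positions of ring B, should close the eight-membered ring C and form the trisubstituted C13=C14 alkene, which can only be Z in this ring.

Step 24
Reactants: 35 tricyclic PMB ether
Product: 36 tricyclic allylic alcohol
Conditions: DDQ, CH2Cl2/pH 7 buffer, 0 °C → rt
Reagents that add atoms: none
Why: Oxidative PMB cleavage frees the 3β hydroxyl without affecting silyl ethers, the acetate or the alkenes.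

Step 25
Reactants: 36 tricyclic allylic alcohol
Product: 38 1β,2β,3β-triol, via osmate ester 37 (not isolated)
Conditions: OsO4 (1.05 equiv), TMEDA, CH2Cl2, −78 °C; then aq. Na2SO3, THF, 50 °C
Reagents that add atoms: osmium tetroxide, O=[Os](=O)(=O)=O
Why: In this hydrogen-bond-directed dihydroxylation the OsO4·TMEDA complex is held by the 3β hydroxyl and should add to C1=C2 from the β face, the face free of the two axial methyls, setting C1 and C2 faster than the undirected ring C alkene reacts.

Step 26
Reactants: 38 1β,2β,3β-triol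
Product: 39 2-acetate
Conditions: Ac2O (1.2 equiv), pyridine, 0 °C
Reagents that add atoms: acetic anhydride, CC(=O)OC(C)=O
Why: Selective acylation: the equatorial C2 hydroxyl should react far faster than the two axial neopentyl hydroxyls at C1 and C3 or the tertiary one at C8.

Step 27
Reactants: 39 2-acetate
Product: 40 1,3-dibenzoate
Conditions: BzCl, DMAP, pyridine, 50 °C
Reagents that add atoms: benzoyl chloride, O=C(Cl)c1ccccc1
Why: Forcing DMAP-catalysed benzoylation esterifies the two remaining secondary (axial) hydroxyls, while the tertiary C8 hydroxyl should stay free.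

Step 28
Reactants: 40 1,3-dibenzoate
Product: 41 11,17-diol
Conditions: HF·pyridine, THF, 0 °C → rt
Reagents that add atoms: none
Why: Acidic fluoride desilylation removes both TBS ethers under conditions that leave the four esters and avoid acyl migration.

Step 29
Reactants: 41 11,17-diol
Product: 42 target CNP0214674.2
Conditions: Dess–Martin periodinane, CH2Cl2, rt
Reagents that add atoms: none
Why: Double Dess–Martin oxidation converts both secondary carbinols into the C11 and C17 ketones under non-basic conditions, so the β-hydroxy ketone is not dehydrated, the β,γ-alkene does not migrate and C9 keeps its equatorial acyl group.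

Compound list
1 | isobutyraldehyde (2-methylpropanal) | CC(C)C=O | starting material
2 | ethyl vinyl ketone (pent-1-en-3-one) | CCC(=O)C=C | starting material
3 | 2,2-dimethyl-5-oxoheptanal | CCC(=O)CCC(C)(C)C=O | intermediate (not isolated)
4 | 2,4,4-trimethylcyclohex-2-en-1-one | CC1=CC(C)(C)CCC1=O | intermediate
5 | vinylmagnesium bromide | C=C[Mg]Br | starting material
6 | 2,3-dibromopropene | C=C(Br)CBr | starting material
7 | bromomagnesium C1=C2 enolate of (3R)-2,4,4-trimethyl-3-vinylcyclohexanone | C=C[C@H]1C(C)=C(O[Mg]Br)CCC1(C)C | intermediate (not isolated)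
8 | (2S,3R)-2-(2-bromoallyl)-2,4,4-trimethyl-3-vinylcyclohexan-1-one | C1C(=O)[C@](CC(Br)=C)(C)[C@H](C=C)C(C)(C)C1 | intermediate
9 | (5R,6S)-6-(2-bromoallyl)-4,4,6-trimethyl-5-vinylcyclohex-2-en-1-one | C1=CC(=O)[C@](CC(Br)=C)(C)[C@H](C=C)C1(C)C | intermediate
10 | 2β,3β-epoxy ketone (epoxide of 9; oxygen cis to the bromoallyl group, trans to vinyl and to the C10 methyl) | O=C1[C@@H]2O[C@@H]2C(C)(C)[C@@H](C=C)[C@]1(C)CC(Br)=C | intermediate
11 | allylic alcohol: 4-(2-bromoallyl)-4,6,6-trimethyl-5-vinylcyclohex-2-en-1-ol, OH cis to the bromoallyl group (3β-OH, C1=C2) | O[C@H]1C=C[C@](CC(Br)=C)(C)[C@H](C=C)C1(C)C | intermediate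
12 | PMB ether of 11 | COc1ccc(CO[C@H]2C=C[C@](CC(Br)=C)(C)[C@H](C=C)C2(C)C)cc1 | intermediate
13 | B-alkyl borane: 12 with the vinyl group turned into CH2CH2–(9-BBN) | COc1ccc(CO[C@H]2C=C[C@](CC(Br)=C)(C)[C@H](CCB3C4CCCC3CCC4)C2(C)C)cc1 | intermediate (not isolated)
14 | bicyclic alkene: trans-decalin (5β-H, 10α-CH3), C1=C2, 3β-OPMB, 4,4-dimethyl, 8-methylene | COc1ccc(CO[C@H]2C=C[C@]3(C)[C@H](CCC(=C)C3)C2(C)C)cc1 | intermediate
15 | 8,17-diol of 14 (C8 epimers) | COc1ccc(CO[C@H]2C=C[C@]3(C)[C@H](CCC(O)(CO)C3)C2(C)C)cc1 | intermediate (not isolated)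
16 | 8-ketone (14 with C8=O in place of the methylene) | COc1ccc(CO[C@H]2C=C[C@]3(C)[C@H](CCC(=O)C3)C2(C)C)cc1 | intermediate
17 | potassium C7=C8 enolate of 16 | COc1ccc(CO[C@H]2C=C[C@]3(C)[C@H](CC=C(O[K])C3)C2(C)C)cc1 | intermediate (not isolated)
18 | 7β-hydroxy-8-ketone | COc1ccc(CO[C@H]2C=C[C@]3(C)[C@H](C[C@H](O)C(=O)C3)C2(C)C)cc1 | intermediate
19 | diosphenol: 7-hydroxy-Δ6-en-8-one (enol of the 7,8-dione) | COc1ccc(CO[C@H]2C=C[C@]3(C)[C@H](C=C(O)C(=O)C3)C2(C)C)cc1 | intermediate
20 | 7-(TBS-oxy)-Δ6-en-8-one | COc1ccc(CO[C@H]2C=C[C@]3(C)[C@H](C=C(O[Si](C)(C)C(C)(C)C)C(=O)C3)C2(C)C)cc1 | intermediate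
21 | 3-methylbut-3-en-1-ol | CC(=C)CCO | starting material
22 | 3-methylbut-3-enal | CC(=C)CC=O | intermediate
23 | lithium dienolate of 20 (8-OLi, C6=C7 and C8=C9) | COc1ccc(CO[C@H]2C=C[C@]3(C)[C@H](C=C(O[Si](C)(C)C(C)(C)C)C(O[Li])=C3)C2(C)C)cc1 | intermediate (not isolated)
24 | aldol adduct: 20 with CH(OH)CH2C(CH3)=CH2 at C9 on the β face (9α-H; C11 epimers) | COc1ccc(CO[C@H]2C=C[C@]3(C)[C@H](C=C(O[Si](C)(C)C(C)(C)C)C(=O)[C@@H]3C(O)CC(C)=C)C2(C)C)cc1 | intermediate
25 | TBS ether of 24 | COc1ccc(CO[C@H]2C=C[C@]3(C)[C@H](C=C(O[Si](C)(C)C(C)(C)C)C(=O)[C@@H]3C(O[Si](C)(C)C(C)(C)C)CC(C)=C)C2(C)C)cc1 | intermediate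
26 | lithium C8=C9 enolate of 25 | COc1ccc(CO[C@H]2C=C[C@]3(C)[C@H](C=C(O[Si](C)(C)C(C)(C)C)C(O[Li])=C3C(O[Si](C)(C)C(C)(C)C)CC(C)=C)C2(C)C)cc1 | intermediate (not isolated)
27 | C9 epimer of 25: 9β-H, C11 arm α (equatorial) | COc1ccc(CO[C@H]2C=C[C@]3(C)[C@H](C=C(O[Si](C)(C)C(C)(C)C)C(=O)[C@H]3C(O[Si](C)(C)C(C)(C)C)CC(C)=C)C2(C)C)cc1 | intermediate
28 | tertiary alcohol: 8α-OH, 8β-vinyl, 7-(TBS-oxy)-Δ6 | COc1ccc(CO[C@H]2C=C[C@]3(C)[C@H](C=C(O[Si](C)(C)C(C)(C)C)[C@](O)(C=C)[C@H]3C(O[Si](C)(C)C(C)(C)C)CC(C)=C)C2(C)C)cc1 | intermediate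
29 | 7-keto-8α-hydroxy compound | COc1ccc(CO[C@H]2C=C[C@]3(C)[C@H](CC(=O)[C@](O)(C=C)[C@H]3C(O[Si](C)(C)C(C)(C)C)CC(C)=C)C2(C)C)cc1 | intermediate
30 | 7β,8α-diol | COc1ccc(CO[C@H]2C=C[C@]3(C)[C@H](C[C@H](O)[C@](O)(C=C)[C@H]3C(O[Si](C)(C)C(C)(C)C)CC(C)=C)C2(C)C)cc1 | intermediate
31 | 7β-acetate | COc1ccc(CO[C@H]2C=C[C@]3(C)[C@H](C[C@H](OC(C)=O)[C@](O)(C=C)[C@H]3C(O[Si](C)(C)C(C)(C)C)CC(C)=C)C2(C)C)cc1 | intermediate
32 | epoxide: 8β-oxiranyl (C17 epimers) | COc1ccc(CO[C@H]2C=C[C@]3(C)[C@H](C[C@H](OC(C)=O)[C@](O)(C4CO4)[C@H]3C(O[Si](C)(C)C(C)(C)C)CC(C)=C)C2(C)C)cc1 | intermediate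
33 | homoallylic alcohol: 8β-CH(OH)CH2CH=CH2 | COc1ccc(CO[C@H]2C=C[C@]3(C)[C@H](C[C@H](OC(C)=O)[C@](O)(C(O)CC=C)[C@H]3C(O[Si](C)(C)C(C)(C)C)CC(C)=C)C2(C)C)cc1 | intermediate
34 | bis-TBS diene (11,17-bis-TBS ether, allyl and methallyl arms) | COc1ccc(CO[C@H]2C=C[C@]3(C)[C@H](C[C@H](OC(C)=O)[C@](O)(C(O[Si](C)(C)C(C)(C)C)CC=C)[C@H]3C(O[Si](C)(C)C(C)(C)C)CC(C)=C)C2(C)C)cc1 | intermediate
35 | tricyclic PMB ether (ring C closed, Z-C13=C14) | COc1ccc(CO[C@H]2C=C[C@]3(C)[C@H](C[C@H](OC(C)=O)[C@]4(O)C(O[Si](C)(C)C(C)(C)C)C/C=C(/C)CC(O[Si](C)(C)C(C)(C)C)[C@H]43)C2(C)C)cc1 | intermediate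
36 | tricyclic allylic alcohol (3β-OH, C1=C2) | O[C@H]1C=C[C@]2(C)[C@H](C[C@H](OC(C)=O)[C@]3(O)C(O[Si](C)(C)C(C)(C)C)C/C=C(/C)CC(O[Si](C)(C)C(C)(C)C)[C@H]32)C1(C)C | intermediate
37 | cyclic osmate ester of 36 across O1 and O2 (β face), TMEDA adduct | O4[C@H]1[C@@H](O[Os]4(=O)=O)[C@]2(C)[C@H](C[C@H](OC(C)=O)[C@]3(O)C(O[Si](C)(C)C(C)(C)C)C/C=C(/C)CC(O[Si](C)(C)C(C)(C)C)[C@H]32)C(C)(C)[C@H]1O.CN(C)CCN(C)C | intermediate (not isolated)
38 | 1β,2β,3β-triol | O[C@H]1[C@@H](O)[C@]2(C)[C@H](C[C@H](OC(C)=O)[C@]3(O)C(O[Si](C)(C)C(C)(C)C)C/C=C(/C)CC(O[Si](C)(C)C(C)(C)C)[C@H]32)C(C)(C)[C@H]1O | intermediate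
39 | 2-acetate (2β,7β-diacetate, 1β,3β-diol) | CC(=O)O[C@H]1[C@@H](O)[C@]2(C)[C@H](C[C@H](OC(C)=O)[C@]3(O)C(O[Si](C)(C)C(C)(C)C)C/C=C(/C)CC(O[Si](C)(C)C(C)(C)C)[C@H]32)C(C)(C)[C@H]1O | intermediate
40 | 1,3-dibenzoate (fully acylated 11,17-bis-TBS ether) | CC(=O)O[C@H]1[C@@H](OC(=O)c2ccccc2)[C@]2(C)[C@H](C[C@H](OC(C)=O)[C@]3(O)C(O[Si](C)(C)C(C)(C)C)C/C=C(/C)CC(O[Si](C)(C)C(C)(C)C)[C@H]32)C(C)(C)[C@H]1OC(=O)c1ccccc1 | intermediate
41 | 11,17-diol | CC(=O)O[C@H]1[C@@H](OC(=O)c2ccccc2)[C@]2(C)[C@H](C[C@H](OC(C)=O)[C@]3(O)C(O)C/C=C(/C)CC(O)[C@H]32)C(C)(C)[C@H]1OC(=O)c1ccccc1 | intermediate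
42 | CNP0214674.2: 2β,7β-diacetoxy-1β,3β-dibenzoyloxy-8α-hydroxy-11,17-dioxo tricycle, (1S,2R,3R,5R,7S,8S,9S,10R), Z-C13=C14 | CC(=O)O[C@H]1[C@@H](OC(=O)c2ccccc2)[C@]2(C)[C@H](C[C@H](OC(C)=O)[C@]3(O)C(=O)C/C=C(/C)CC(=O)[C@H]32)C(C)(C)[C@H]1OC(=O)c1ccccc1 | target

Total step count: 29. Longest linear sequence: 28 steps (steps 1–11 and 13–29; step 12 prepares aldehyde 22 separately).

The three steps most likely to fail

1. Step 2 (key step). The vinyl transfer to this α-methyl, γ,γ-dimethyl enone may proceed with poor enantiofacial discrimination. C-alkylation of the crowded magnesium enolate may also be slow enough for proton exchange and O-alkylation to take over. The fallback sets out from 4 and comes back at 8, and separates the two bond formations. The copper-catalysed conjugate addition of 5 is run with Me3SiCl present, so the enolate is captured and isolated as silyl enol ether F1. Its enantiomeric purity can then be optimised at this simpler two-component stage. MeLi in THF releases the regiodefined lithium enolate F2. This more reactive enolate is alkylated with 6 in THF/HMPA at −78 → 0 °C, again anti to the vinyl group, to give 8.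

2. Step 15. Removal of the hindered C9 proton may be slow, so that β-elimination of the C11 silyloxy group or incomplete epimerisation intervenes, and the reprotonation may not be fully face-selective. The fallback sets out from 24 and comes back at 27; it adds hydrogen to C9 last instead of inverting C9. Mesylation and elimination (MsCl, Et3N) convert 24 into alkylidene enone F3. Copper-catalysed conjugate borylation (B2pin2, CuCl, NaOtBu, a diphosphine, MeOH) places boron on C11, and the copper enolate is protonated at C9 anti to the C10 methyl, giving β-boryl ketone F4. Oxidation with NaBO3 gives β-hydroxy ketone F5 with the C11 arm equatorial. Silylation (TBSOTf, 2,6-lutidine) gives 27.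

3. Step 25. Osmylation of the trisubstituted ring C alkene may compete with the directed reaction at C1=C2, possibly with delivery by the C8 hydroxyl across the eight-membered ring. The fallback sets out from 34 and comes back at 40. It moves ring A oxidation ahead of ring closure, so the only competitors are two less electron-rich terminal alkenes without a nearby hydroxyl. DDQ converts 34 into allylic alcohol F6. OsO4·TMEDA at −78 °C with sulfite work-up gives triol F7. Selective acetylation at O2 gives monoacetate F8, and forcing benzoylation gives dibenzoate F9. Ring-closing metathesis with RuCl2(=CHPh)(PCy3)(H2IMes) then closes ring C and gives 40.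

Further compounds
F1 | step 2 | trimethylsilyl enol ether of (3R)-2,4,4-trimethyl-3-vinylcyclohexanone (C1=C2) | C=C[C@H]1C(C)=C(O[Si](C)(C)C)CCC1(C)C
F2 | step 2 | lithium C1=C2 enolate of (3R)-2,4,4-trimethyl-3-vinylcyclohexanone | C=C[C@H]1C(C)=C(O[Li])CCC1(C)C
F3 | step 15 | alkylidene enone: 20 with C9=C11H–CH2C(CH3)=CH2 (alkene geometry not controlled) | COc1ccc(CO[C@H]2C=C[C@]3(C)[C@H](C=C(O[Si](C)(C)C(C)(C)C)C(=O)C3=CCC(C)=C)C2(C)C)cc1
F4 | step 15 | β-boryl ketone: 9β-H, C11 bearing the pinacolboryl group (C11 epimers) | COc1ccc(CO[C@H]2C=C[C@]3(C)[C@H](C=C(O[Si](C)(C)C(C)(C)C)C(=O)[C@H]3C(B4OC(C)(C)C(C)(C)O4)CC(C)=C)C2(C)C)cc1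
F5 | step 15 | β-hydroxy ketone: 9β-H, C11–OH (C11 epimers) | COc1ccc(CO[C@H]2C=C[C@]3(C)[C@H](C=C(O[Si](C)(C)C(C)(C)C)C(=O)[C@H]3C(O)CC(C)=C)C2(C)C)cc1
F6 | step 25 | allylic alcohol: 34 without the PMB group (3β-OH, C1=C2, open diene) | O[C@H]1C=C[C@]2(C)[C@H](C[C@H](OC(C)=O)[C@](O)(C(O[Si](C)(C)C(C)(C)C)CC=C)[C@H]2C(O[Si](C)(C)C(C)(C)C)CC(C)=C)C1(C)C
F7 | step 25 | 1β,2β,3β-triol of the open diene | O[C@H]1[C@@H](O)[C@]2(C)[C@H](C[C@H](OC(C)=O)[C@](O)(C(O[Si](C)(C)C(C)(C)C)CC=C)[C@H]2C(O[Si](C)(C)C(C)(C)C)CC(C)=C)C(C)(C)[C@H]1O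
F8 | step 25 | 2-acetate of F7 | CC(=O)O[C@H]1[C@@H](O)[C@]2(C)[C@H](C[C@H](OC(C)=O)[C@](O)(C(O[Si](C)(C)C(C)(C)C)CC=C)[C@H]2C(O[Si](C)(C)C(C)(C)C)CC(C)=C)C(C)(C)[C@H]1O
F9 | step 25 | 1,3-dibenzoate of F8 (open diene) | CC(=O)O[C@H]1[C@@H](OC(=O)c2ccccc2)[C@]2(C)[C@H](C[C@H](OC(C)=O)[C@](O)(C(O[Si](C)(C)C(C)(C)C)CC=C)[C@H]2C(O[Si](C)(C)C(C)(C)C)CC(C)=C)C(C)(C)[C@H]1OC(=O)c1ccccc1
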